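Q forms as E meets X, so first find which concentration sets the order of that rate.

common to all: E 0.050 M; G 9.7 mM (held)

|  | X | remark | time |
|---|---|---|---|
| violet | 0.084 M | run made earlier |  |
| ochre | 0.13 M | run made earlier |  |
| flask | 0.0600 M |  | 2.5 min |

- violet (time / s: Q / %, D / %): 10.0: 2.8, 0; 15.0: 4.6, 0.3; 40.0: 12.5, 0.4; 90.0: 23.6, 1.5
- ochre (time / s: Q / %, D / %): 10.0: 5.4, 0.2; 15.0: 8.6, 1.5; 40.0: 18.0, 0.7; 90.0: 34.7, 1.9

(standard deviation of a reading: 0.5 percentage points)

1. concentration of Q at 2.5 min, in M
2. concentration of D at 2.5 min, in M

- percent here means E units held: one D counts as two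
- at the start none of Z is dissolved
- steps under discussion: E + X -> Q; E + Z -> J; X -> L; E + Q -> D; G <-> Z

Read both runs at their last point, 90.0 s. Treat the loss of E as attenuation: hold c_X at its charge (the pseudo-first-order picture), and the share of E turned into Q is one minus e to the power −θ, with θ = k·c_X·t. The violet run gives k = 0.0356 /M/s and the ochre run 0.0364 /M/s, though ochre holds 1.55 times the X. So take the rate as first order in X and carry the mean, 0.0360 /M/s, the apparent constant for Q per molar X.

Charge the new flask with X at 0.0600 M and stop it at 2.5 min. Its c_X·t is larger than violet's last and smaller than ochre's, although its X is lower than in either run and its time longer than either last reading; since θ depends on that product, run no further calibration first and accept the extrapolation. Then θ = 0.324, and I expect 0.0138 M of Q. Expect that on the high side: this flask charges X at 1.20 times E, and θ counts X as held. Leave D unreckoned, since its last readings, 1.5% and 1.9%, stand against a scatter of 0.5 percentage points.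

The forecast gave 0.0125 M of Q and 7.000 × 10⁻⁴ M of D, holding that “the reaction looks first order in X”.

The flask gives 0.0130 M of Q and 7.74 × 10⁻⁴ M of D, against my 0.0138 M of Q; X then stood at 76.9% of its charge, not at the full charge θ assumed.

    E + X → Q (k = 0.0420 /M/s)
    E + Z → J (k = 0.0270 /M/s)
    X → L (k = 1.40 × 10⁻⁵ /s)
    E + Q → D (k = 0.0180 /M/s)
    G ⇌ Z, rate k5*(csat - [Z]) (kL = 0.0590 /s)

Now take the neighbour flask charged with 0.15 M of X, stopped at the same time: θ = 0.810, so the carried constant gives 0.0278 M of Q. The computed result there is 0.0265 M, with X at 81.3% of its charge.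

All runs stem from a simulated flask with made-up constants; scatter was added.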